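**Retrosynthetic overview**

1. Target 24 ← heptamethyl ether 23 (BBr3) ← aldehyde 21 + phosphonate 22; the Horner–Wadsworth–Emmons reaction builds the (E)-styryl group on C4 of ring A.
2. Feature used: in ring A, C3a lies between C7a (which carries O1) and C4, and the carbon on C4 can be an aldehyde imine whose nitrogen guides rhodium into the C3a–H bond. The C3–C3a bond is therefore cut back to the (E)-triaryl enol ether imine 19, in which the two aryl groups are cis so that syn addition gives the trans ring.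
3. Enol ether 18 ← 4-methoxyphenylboronic acid 17 + (Z)-bromo enol ether 16 ← 3-hydroxy-5-methoxybenzaldehyde 15 + gem-dibromoalkene 14 of the ring-B aldehyde 13. Making the C–O bond first and the C–C bond second fixes both the regiochemistry and the alkene geometry, which hydroboration of an unsymmetrical diarylalkyne would not.
4. Ring-B dihydrobenzofuran 11 ← benzylic C–H insertion of a donor/donor rhodium carbene (diazo compound 9 from ketone 7), then C2 epimerisation to trans; 7 comes from 5-bromo-o-vanillin 1, 4-methoxybenzyl chloride 2 and 1-bromo-3,5-dimethoxybenzene 4.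
5. Ring order: the dihydrofuran fused to ring B first (step 5), the dihydrofuran fused to ring A second (step 12).

Key step: step 12

Locants: unprimed for the styryl-bearing dihydrobenzofuran (its benzene ring is ring A), primed for the second dihydrobenzofuran (its benzene ring is ring B). RB = (2R,3R)-3-(3,5-dimethoxyphenyl)-7-methoxy-2-(4-methoxyphenyl)-2,3-dihydro-1-benzofuran-5-yl.

Assumption: Rh2(R-PTAD)4 (step 5) and the (S,R,R)-phosphoramidite (step 12) are taken to induce the configurations drawn; if either sense of induction is opposite, the mirror-image catalyst or ligand is used with nothing else changed.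

**Route**

Step 1
Reactants: 1 5-bromo-2-hydroxy-3-methoxybenzaldehyde; 2 4-methoxybenzyl chloride
Product: 3 5-bromo-3-methoxy-2-[(4-methoxybenzyl)oxy]benzaldehyde
Conditions: K2CO3, n-Bu4NI (cat.), DMF, 60 °C
Reagents that add atoms: none
Why: Williamson ether synthesis; the phenoxide of 1 displaces chloride from the benzylic chloride, and the aldehyde and aryl bromide are inert.

Step 2
Reactants: 3 5-bromo-3-methoxy-2-[(4-methoxybenzyl)oxy]benzaldehyde; 4 1-bromo-3,5-dimethoxybenzene
Product: 6 rac-{5-bromo-3-methoxy-2-[(4-methoxybenzyl)oxy]phenyl}(3,5-dimethoxyphenyl)methanol, via 3,5-dimethoxyphenylmagnesium bromide 5 (not isolated)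
Conditions: 4, Mg, I2 (cat.), THF, reflux; then 3, THF, 0 °C; H2O
Reagents that add atoms: none
Why: Grignard formation and 1,2-addition to the aldehyde; at 0 °C an arylmagnesium halide does not exchange with the aryl bromide of 3, and the racemic carbinol centre is removed in step 3.

Step 3
Reactants: 6 rac-diarylmethanol
Product: 7 {5-bromo-3-methoxy-2-[(4-methoxybenzyl)oxy]phenyl}(3,5-dimethoxyphenyl)methanone
Conditions: Dess–Martin periodinane, CH2Cl2, rt
Reagents that add atoms: none
Why: Dess–Martin oxidation of a diarylmethanol to the benzophenone under near-neutral conditions that leave the 4-methoxybenzyl ether untouched.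

Step 4
Reactants: 7 diaryl ketone
Product: 8 hydrazone of 7 (E/Z mixture, of no consequence)
Conditions: N2H4·H2O (10 equiv), AcOH (cat.), EtOH, 80 °C
Reagents that add atoms: hydrazine NN
Why: Hydrazone formation by condensation of the ketone with hydrazine, the excess of which suppresses azine formation.

Step 5
Reactants: 8 hydrazone
Product: 10 (2S,3R)-5-bromo-3-(3,5-dimethoxyphenyl)-7-methoxy-2-(4-methoxyphenyl)-2,3-dihydro-1-benzofuran (cis), via diaryldiazomethane 9 (not isolated)
Conditions: MnO2, CH2Cl2, 0 °C, filter; then Rh2(R-PTAD)4 (1 mol %), CH2Cl2, 0 °C (PTAD = (1-adamantyl)(phthalimido)acetate)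
Reagents that add atoms: none
Why: MnO2 dehydrogenates the hydrazone to the donor/donor diazo compound, whose rhodium carbene inserts into the ether benzylic C–H bond in a 1,5 manner (enantioselective intramolecular C–H insertion); the chiral carboxylate ligands set C3' and the hydride-shift/ring-closure path gives the cis-2,3-diaryl ring.

Step 6
Reactants: 10 cis-(2S,3R) bromide
Product: 11 (2R,3R)-5-bromo-3-(3,5-dimethoxyphenyl)-7-methoxy-2-(4-methoxyphenyl)-2,3-dihydro-1-benzofuran (trans; RB–Br)
Conditions: CF3CO2H, CH2Cl2 (dilute), 0 °C to rt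
Reagents that add atoms: none
Why: Acid-catalysed epimerisation at C2'; reversible ionisation of the C2'–O bond to the 4-methoxybenzylic cation and re-closure by the phenol oxygen under thermodynamic control should give the trans isomer, while C3' is not involved and keeps its configuration.

Step 7
Reactants: 11 RB–Br
Product: 13 (2R,3R)-3-(3,5-dimethoxyphenyl)-7-methoxy-2-(4-methoxyphenyl)-2,3-dihydro-1-benzofuran-5-carbaldehyde (RB–CHO), via aryllithium 12 (not isolated)
Conditions: n-BuLi, THF, −78 °C; DMF, −78 to 0 °C; H2O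
Reagents that add atoms: N,N-dimethylformamide CN(C)C=O
Why: Bromine–lithium exchange followed by formylation of the aryllithium with DMF (Bouveault-type formylation); exchange at −78 °C is faster than deprotonation at the benzylic positions.

Step 8
Reactants: 13 RB–CHO
Product: 14 (2R,3R)-5-(2,2-dibromoethenyl)-3-(3,5-dimethoxyphenyl)-7-methoxy-2-(4-methoxyphenyl)-2,3-dihydro-1-benzofuran (RB–CH=CBr2)
Conditions: CBr4, PPh3, Zn, CH2Cl2, rt
Reagents that add atoms: tetrabromomethane BrC(Br)(Br)Br
Why: Corey–Fuchs dibromoolefination, a Wittig reaction of the aldehyde with Ph3P=CBr2 made in the flask; the zinc variant avoids Ph3PBr2 and so spares the acid-sensitive dihydrofuran.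

Step 9
Reactants: 14 RB–CH=CBr2; 15 3-hydroxy-5-methoxybenzaldehyde
Product: 16 3-{[(Z)-1-bromo-2-RB-ethenyl]oxy}-5-methoxybenzaldehyde (aryloxy trans to RB, bromine cis to RB)
Conditions: CuI (10 mol %), 2,2'-bipyridine (20 mol %), K3PO4, toluene, 110 °C
Reagents that add atoms: none
Why: Copper-catalysed Ullmann-type C–O coupling of a 1,1-dibromoalkene with a phenol; the C–Br bond trans to the aryl group is the less hindered and reacts first, and K3PO4 is too weak to eliminate HBr from the product, so the aryloxy group should end trans to RB.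

Step 10
Reactants: 16 (Z)-bromo enol ether; 17 4-methoxyphenylboronic acid
Product: 18 3-methoxy-5-{[(E)-1-(4-methoxyphenyl)-2-RB-ethenyl]oxy}benzaldehyde (4-methoxyphenyl cis to RB)
Conditions: Pd(PPh3)4 (5 mol %), K2CO3, 1,4-dioxane/H2O, 80 °C
Reagents that add atoms: none
Why: Suzuki–Miyaura coupling of the α-bromo enol ether with retention of alkene geometry, which places the 4-methoxyphenyl group cis to RB and so fixes the (E)-enol ether needed for a trans ring closure.

Step 11
Reactants: 18 (E)-enol ether aldehyde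
Product: 19 (E)-N-benzyl aldimine of 18
Conditions: BnNH2 (1.05 equiv), 4 Å MS, CH2Cl2, rt; filtered, concentrated and used directly
Reagents that add atoms: benzylamine NCc1ccccc1
Why: Imine condensation of an aryl aldehyde with a primary amine, driven by removal of water; the (E)-aldimine forms.

Step 12
Reactants: 19 (E)-N-benzyl aldimine of the (E)-triaryl enol ether
Product: 20 (E)-N-benzyl-1-[(2S,3S)-6-methoxy-2-(4-methoxyphenyl)-3-RB-2,3-dihydro-1-benzofuran-4-yl]methanimine
Conditions: [RhCl(coe)2]2 (5 mol %), (S)-BINOL N,N-bis[(R)-1-phenylethyl]phosphoramidite (15 mol %), toluene, 75 °C (coe = cyclooctene)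
Reagents that add atoms: none
Why: Monovalent rhodium held by the imine nitrogen adds oxidatively into the ring-A C–H bond between the imine carbon and the aryloxy oxygen (the future C3a), the tethered alkene inserts into Rh–H with hydride going to the oxygen-bearing carbon, and C–C reductive elimination from the six-membered rhodacycle forms C3–C3a and returns monovalent rhodium. The closest known reaction type is the imine-directed rhodium-catalysed intramolecular hydroarylation of trisubstituted aryl enol ethers to 2-aryl-2,3-dihydrobenzofuran-3-carboxylates, together with the phosphoramidite-controlled asymmetric cyclisation of aryl vinyl ether imines. The dihydrofuran closes in a formally 5-endo-trig mode, which is open here because the bond is made by reductive elimination at the metal and not by attack of a free aryl species on the alkene. C2 and C3 are created together by net syn addition of C3a and H: with the two aryl groups cis on the (E)-enol ether, syn addition can only give the trans-2,3-diaryl ring, and the alkene face is chosen by the chiral phosphoramidite, which should override the distant ring-B centres and give (2S,3S). The step needs site selectivity for this C–H bond over the other ortho C–H bond (the future C5–H), secured because metalation there cannot reach the alkene and is reversible, and it needs the enol ether geometry to hold, secured because the cyclic alkylrhodium intermediate cannot rotate about the former double bond before it eliminates.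

Step 13
Reactants: 20 cyclised N-benzyl aldimine
Product: 21 (2S,3S)-6-methoxy-2-(4-methoxyphenyl)-3-RB-2,3-dihydro-1-benzofuran-4-carbaldehyde
Conditions: 1 M aq. HCl, THF, rt
Reagents that add atoms: water O
Why: Acid-catalysed hydrolysis of the aldimine; dilute aqueous acid at room temperature does not ionise the dihydrofuran C2–O bonds.

Step 14
Reactants: 21 aldehyde; 22 diethyl (4-methoxybenzyl)phosphonate
Product: 23 heptamethyl ether of the target: (2S,3S)-6-methoxy-2-(4-methoxyphenyl)-4-[(E)-2-(4-methoxyphenyl)ethenyl]-3-RB-2,3-dihydro-1-benzofuran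
Conditions: KOtBu, THF, 0 °C to rt
Reagents that add atoms: none
Why: Horner–Wadsworth–Emmons olefination of the aryl aldehyde with the benzylphosphonate anion, which gives the (E)-stilbene; neither aldehyde nor dihydrofurans carry base-labile centres.

Step 15
Reactants: 23 heptamethyl ether
Product: 24 CNP0172909.1 (target)
Conditions: BBr3 (excess), CH2Cl2, −78 to 0 °C; then MeOH, H2O
Reagents that add atoms: none
Why: Lewis-acid cleavage of the seven aryl methyl ethers by BBr3 (bromide attack on the methyl group of the boron-complexed ether); both dihydrofurans are already the thermodynamic trans isomers, so reversible C2–O ionisation should not change their configuration.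

**Compound list**

1 | 5-bromo-2-hydroxy-3-methoxybenzaldehyde | O=Cc1cc(Br)cc(OC)c1O | starting material
2 | 4-methoxybenzyl chloride | COc1ccc(CCl)cc1 | starting material
3 | 5-bromo-3-methoxy-2-[(4-methoxybenzyl)oxy]benzaldehyde | COc1ccc(COc2c(OC)cc(Br)cc2C=O)cc1 | intermediate
4 | 1-bromo-3,5-dimethoxybenzene | COc1cc(Br)cc(OC)c1 | starting material
5 | 3,5-dimethoxyphenylmagnesium bromide (not isolated) | COc1cc([Mg]Br)cc(OC)c1 | intermediate
6 | rac-{5-bromo-3-methoxy-2-[(4-methoxybenzyl)oxy]phenyl}(3,5-dimethoxyphenyl)methanol | COc1ccc(COc2c(OC)cc(Br)cc2C(O)c2cc(OC)cc(OC)c2)cc1 | intermediate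
7 | {5-bromo-3-methoxy-2-[(4-methoxybenzyl)oxy]phenyl}(3,5-dimethoxyphenyl)methanone | COc1ccc(COc2c(OC)cc(Br)cc2C(=O)c2cc(OC)cc(OC)c2)cc1 | intermediate
8 | hydrazone of 7 | COc1ccc(COc2c(OC)cc(Br)cc2C(=NN)c2cc(OC)cc(OC)c2)cc1 | intermediate
9 | 5-bromo-1-[diazo(3,5-dimethoxyphenyl)methyl]-3-methoxy-2-[(4-methoxybenzyl)oxy]benzene (not isolated) | COc1ccc(COc2c(OC)cc(Br)cc2C(=[N+]=[N-])c2cc(OC)cc(OC)c2)cc1 | intermediate
10 | (2S,3R)-5-bromo-3-(3,5-dimethoxyphenyl)-7-methoxy-2-(4-methoxyphenyl)-2,3-dihydro-1-benzofuran (cis) | Brc1cc(OC)c2c(c1)[C@@H](c1cc(OC)cc(OC)c1)[C@@H](c1ccc(OC)cc1)O2 | intermediate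
11 | (2R,3R)-5-bromo-3-(3,5-dimethoxyphenyl)-7-methoxy-2-(4-methoxyphenyl)-2,3-dihydro-1-benzofuran (trans, RB–Br) | Brc1cc(OC)c2c(c1)[C@@H](c1cc(OC)cc(OC)c1)[C@H](c1ccc(OC)cc1)O2 | intermediate
12 | RB–Li, the 5-lithio derivative of 11 (not isolated) | [Li]c1cc(OC)c2c(c1)[C@@H](c1cc(OC)cc(OC)c1)[C@H](c1ccc(OC)cc1)O2 | intermediate
13 | (2R,3R)-3-(3,5-dimethoxyphenyl)-7-methoxy-2-(4-methoxyphenyl)-2,3-dihydro-1-benzofuran-5-carbaldehyde | O=Cc1cc(OC)c2c(c1)[C@@H](c1cc(OC)cc(OC)c1)[C@H](c1ccc(OC)cc1)O2 | intermediate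
14 | (2R,3R)-5-(2,2-dibromoethenyl)-3-(3,5-dimethoxyphenyl)-7-methoxy-2-(4-methoxyphenyl)-2,3-dihydro-1-benzofuran | BrC(Br)=Cc1cc(OC)c2c(c1)[C@@H](c1cc(OC)cc(OC)c1)[C@H](c1ccc(OC)cc1)O2 | intermediate
15 | 3-hydroxy-5-methoxybenzaldehyde | COc1cc(O)cc(C=O)c1 | starting material
16 | 3-{[(Z)-1-bromo-2-RB-ethenyl]oxy}-5-methoxybenzaldehyde | O=Cc1cc(OC)cc(O/C(Br)=C/c2cc(OC)c3c(c2)[C@@H](c2cc(OC)cc(OC)c2)[C@H](c2ccc(OC)cc2)O3)c1 | intermediate
17 | 4-methoxyphenylboronic acid | COc1ccc(B(O)O)cc1 | starting material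
18 | 3-methoxy-5-{[(E)-1-(4-methoxyphenyl)-2-RB-ethenyl]oxy}benzaldehyde | O=Cc1cc(OC)cc(O/C(=C/c2cc(OC)c3c(c2)[C@@H](c2cc(OC)cc(OC)c2)[C@H](c2ccc(OC)cc2)O3)c2ccc(OC)cc2)c1 | intermediate
19 | (E)-N-benzyl aldimine of 18 | c1ccccc1C/N=C/c1cc(OC)cc(O/C(=C/c2cc(OC)c3c(c2)[C@@H](c2cc(OC)cc(OC)c2)[C@H](c2ccc(OC)cc2)O3)c2ccc(OC)cc2)c1 | intermediate
20 | (E)-N-benzyl-1-[(2S,3S)-6-methoxy-2-(4-methoxyphenyl)-3-RB-2,3-dihydro-1-benzofuran-4-yl]methanimine | c1ccccc1C/N=C/c1cc(OC)cc2c1[C@H](c1cc(OC)c3c(c1)[C@@H](c1cc(OC)cc(OC)c1)[C@H](c1ccc(OC)cc1)O3)[C@@H](c1ccc(OC)cc1)O2 | intermediate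
21 | (2S,3S)-6-methoxy-2-(4-methoxyphenyl)-3-RB-2,3-dihydro-1-benzofuran-4-carbaldehyde | O=Cc1cc(OC)cc2c1[C@H](c1cc(OC)c3c(c1)[C@@H](c1cc(OC)cc(OC)c1)[C@H](c1ccc(OC)cc1)O3)[C@@H](c1ccc(OC)cc1)O2 | intermediate
22 | diethyl (4-methoxybenzyl)phosphonate | CCOP(=O)(Cc1ccc(OC)cc1)OCC | starting material
23 | heptamethyl ether of the target, (2S,3S)-6-methoxy-2-(4-methoxyphenyl)-4-[(E)-2-(4-methoxyphenyl)ethenyl]-3-RB-2,3-dihydro-1-benzofuran | COc1ccc(/C=C/c2cc(OC)cc3c2[C@H](c2cc(OC)c4c(c2)[C@@H](c2cc(OC)cc(OC)c2)[C@H](c2ccc(OC)cc2)O4)[C@@H](c2ccc(OC)cc2)O3)cc1 | intermediate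
24 | CNP0172909.1, (2S,3S)-2-(4-hydroxyphenyl)-4-[(E)-2-(4-hydroxyphenyl)ethenyl]-3-[(2R,3R)-3-(3,5-dihydroxyphenyl)-7-hydroxy-2-(4-hydroxyphenyl)-2,3-dihydro-1-benzofuran-5-yl]-2,3-dihydro-1-benzofuran-6-ol | Oc1ccc(/C=C/c2cc(O)cc3c2[C@H](c2cc(O)c4c(c2)[C@@H](c2cc(O)cc(O)c2)[C@H](c2ccc(O)cc2)O4)[C@@H](c2ccc(O)cc2)O3)cc1 | target

**Step count and risks**

Total step count: 15. Longest linear sequence: 15 steps (1 to 24); compounds 2, 4, 15, 17 and 22 are bought and enter directly.

Steps most likely to fail: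

1. Step 12. The crowded triaryl alkene may insert too slowly into the Rh–H bond, or the ligand may give poor facial selectivity against the ring-B centres. The fallback uses auxiliary control with a more electron-rich achiral phosphine. It sets out from aldehyde 18: condensation with 1-aminoindane (the enantiomer that delivers the (2S,3S) ring; 4 Å MS, CH2Cl2) gives the (E)-N-(indan-1-yl) aldimine of 18 F1. [RhCl(coe)2]2 with ferrocenyl(dicyclohexyl)phosphine in toluene at 75 °C should cyclise it, the chiral amine now choosing the alkene face, to the N-indanyl aldimine of the cyclised aldehyde F2. Hydrolysis with 1 M aq. HCl in THF returns the route at aldehyde 21, where any minor diastereomer is removed.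

2. Step 15. During Lewis-acid demethylation the stilbene may be protonated and attacked by ring B in a Friedel–Crafts closure, or the dihydrofurans may open. The fallback removes the methyl groups before the stilbene exists and finishes with fluoride. It sets out from aldehyde 21: BBr3 in CH2Cl2 gives the hexaphenol aldehyde F3, and TBSCl/imidazole in DMF gives the hexakis(tert-butyldimethylsilyl) ether aldehyde F4. Diethyl [4-(tert-butyldimethylsilyloxy)benzyl]phosphonate F5 is made from diethyl (4-hydroxybenzyl)phosphonate and TBSCl. Horner–Wadsworth–Emmons reaction of F4 with F5 (NaH, THF, 0 °C) gives the heptakis(silyl) ether of the target F6, and n-Bu4NF/AcOH in THF returns the route at target 24.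

3. Step 9. The bromo enol ether may lose HBr to the ynol ether under the basic copper conditions, or a second phenol may couple to give the ketene acetal. The fallback makes the C–O bond by oxidative coupling of an alkenylboronate instead. It sets out from bromide 11: Sonogashira coupling with 4-ethynylanisole (Pd(PPh3)2Cl2, CuI, Et3N, 60 °C) gives the diarylalkyne F7. Copper-catalysed syn-hydroboration (CuCl, PPh3, NaOtBu, B2pin2, MeOH, THF) gives the (Z)-alkenylboronate with boron on the anisyl-bearing carbon F8, after chromatographic removal of the regioisomer that this unsymmetrical alkyne also forms. Chan–Lam O-vinylation of phenol 15 (Cu(OAc)2, pyridine, 4 Å MS, air, CH2Cl2), with retention of geometry, returns the route at enol ether 18.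

**Further compounds**

F1 | step 12 | (E)-N-(indan-1-yl) aldimine of 18 (the single-enantiomer auxiliary is drawn without its configuration here and in F2) | c1ccc2c(c1)CCC2/N=C/c1cc(OC)cc(O/C(=C/c2cc(OC)c3c(c2)[C@@H](c2cc(OC)cc(OC)c2)[C@H](c2ccc(OC)cc2)O3)c2ccc(OC)cc2)c1
F2 | step 12 | (E)-N-(indan-1-yl) aldimine of 21 | c1ccc2c(c1)CCC2/N=C/c1cc(OC)cc2c1[C@H](c1cc(OC)c3c(c1)[C@@H](c1cc(OC)cc(OC)c1)[C@H](c1ccc(OC)cc1)O3)[C@@H](c1ccc(OC)cc1)O2
F3 | step 15 | hexaphenol aldehyde, (2S,3S)-3-[(2R,3R)-3-(3,5-dihydroxyphenyl)-7-hydroxy-2-(4-hydroxyphenyl)-2,3-dihydro-1-benzofuran-5-yl]-6-hydroxy-2-(4-hydroxyphenyl)-2,3-dihydro-1-benzofuran-4-carbaldehyde | O=Cc1cc(O)cc2c1[C@H](c1cc(O)c3c(c1)[C@@H](c1cc(O)cc(O)c1)[C@H](c1ccc(O)cc1)O3)[C@@H](c1ccc(O)cc1)O2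
F4 | step 15 | hexakis(tert-butyldimethylsilyl) ether of F3 | O=Cc1cc(O[Si](C)(C)C(C)(C)C)cc2c1[C@H](c1cc(O[Si](C)(C)C(C)(C)C)c3c(c1)[C@@H](c1cc(O[Si](C)(C)C(C)(C)C)cc(O[Si](C)(C)C(C)(C)C)c1)[C@H](c1ccc(O[Si](C)(C)C(C)(C)C)cc1)O3)[C@@H](c1ccc(O[Si](C)(C)C(C)(C)C)cc1)O2
F5 | step 15 | diethyl [4-(tert-butyldimethylsilyloxy)benzyl]phosphonate | CCOP(=O)(Cc1ccc(O[Si](C)(C)C(C)(C)C)cc1)OCC
F6 | step 15 | heptakis(tert-butyldimethylsilyl) ether of 24 | CC(C)(C)[Si](C)(C)Oc1ccc(/C=C/c2cc(O[Si](C)(C)C(C)(C)C)cc3c2[C@H](c2cc(O[Si](C)(C)C(C)(C)C)c4c(c2)[C@@H](c2cc(O[Si](C)(C)C(C)(C)C)cc(O[Si](C)(C)C(C)(C)C)c2)[C@H](c2ccc(O[Si](C)(C)C(C)(C)C)cc2)O4)[C@@H](c2ccc(O[Si](C)(C)C(C)(C)C)cc2)O3)cc1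
F7 | step 9 | (2R,3R)-3-(3,5-dimethoxyphenyl)-7-methoxy-2-(4-methoxyphenyl)-5-[(4-methoxyphenyl)ethynyl]-2,3-dihydro-1-benzofuran | COc1ccc(C#Cc2cc(OC)c3c(c2)[C@@H](c2cc(OC)cc(OC)c2)[C@H](c2ccc(OC)cc2)O3)cc1
F8 | step 9 | 2-[(Z)-1-(4-methoxyphenyl)-2-RB-ethenyl]-4,4,5,5-tetramethyl-1,3,2-dioxaborolane (boron trans to RB) | CC1(C)OB(/C(=C/c2cc(OC)c3c(c2)[C@@H](c2cc(OC)cc(OC)c2)[C@H](c2ccc(OC)cc2)O3)c2ccc(OC)cc2)OC1(C)C
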